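**Plan**

1. Retrosynthesis: the senecioate (O–C9) and tiglate (O–C8) C–O bonds are cut first, then the C1–C10 bond of ring A, then the C4–C5 bond. The C7 isopropenyl group and C8 are joined back into a gem-dimethylcyclopropane (C8–C11 bond), which makes ring B the enone of (+)-3-carene.
2. Forward: an acetyl unit (C1, C2) and a Z-propenyl unit (C3, C4, C15) are added at C9 of the carene enone, and a dianionic oxy-Cope rearrangement across this temporary C2–C9 bond moves the chain to C5 (C4–C5 bond).
3. Ring A is then closed at C1–C10 by intramolecular oxidative coupling of the two ketone enolates of the 2,9-dione. This works because the C2 carbonyl and the C9 oxygen stand 1,4 across C1–C10, and because C8, the other α-carbon of the C9 ketone, is a bridgehead of the C7–C8–C11 cyclopropane, so this ketone can enolize only toward C10.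
4. A strain-releasing homodienyl [1,5]-hydrogen shift of the C9 silyl enol ether then opens the cyclopropane. It gives the isopropenyl group, puts hydrogen on C10 cis to the C5 methyl group and moves the enol ether to C8=C9, from which O8 (bromination, carboxylate displacement) and O9 (hydride, esterification) are installed.
5. Stereochemistry: C7 from the chiral pool; C5 and C4 from the chair [3,3] array on the face anti to the cyclopropane, using the Z alkene; C10 from the suprafacial hydrogen shift; C8 from axial bromination then SN2 inversion; C9 from equatorial hydride delivery.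

Key step: step 5

Remark: locants follow the eremophilane skeleton of the target and are kept for all intermediates (ring A = C1–C5 and C10, ring B = C5–C10, C11–C13 = isopropenyl carbons, C14 on C5, C15 on C4). β is the face of ring B that carries C14, α the other face. The C2 carbinol of diol 7 is drawn as expected from chelation control (either epimer should serve), and 12 is drawn cis-fused (its C10 configuration is erased in step 7).

**Step 1**
Reactants: 1 (+)-3-carene
Product: 2 (1R,6S)-4,7,7-trimethylbicyclo[4.1.0]hept-3-en-2-one (car-3-en-5-one)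
Conditions: t-BuOOH (70% aq), CrO3 (5 mol %), CH2Cl2, rt
Reagents that add atoms: tert-butyl hydroperoxide, CC(C)(C)OO
Why: Chromium-catalysed allylic oxidation, in which hydrogen abstraction should be preferred at the ring CH2 next to the CH= carbon (future C9) because the allyl radical then has a tertiary terminus, oxygen ending on the secondary terminus to give the β-methyl enone; no stereocenter is formed.

**Step 2**
Reactants: 2 car-3-en-5-one; 3 ethyl vinyl ether
Product: 5 1-[(1R,6S)-2-hydroxy-4,7,7-trimethylbicyclo[4.1.0]hept-3-en-2-yl]ethan-1-one (α-acetyl ketol), via ethoxyvinyl carbinol 4 (not isolated)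
Conditions: 3, t-BuLi, THF, −78 → 0 °C; then 2, −78 °C; H2O; then oxalic acid (cat.), THF/H2O, 0 °C
Reagents that add atoms: water, O
Why: 1,2-Addition of an acyl-anion equivalent (1-ethoxyvinyllithium) to the enone carbonyl followed by mild enol ether hydrolysis; the nucleophile should enter C9 on the α face, anti to the endo methyl group of the β-oriented CMe2 bridge, so the acetyl group of 5 is α.

**Step 3**
Reactants: 5 α-acetyl ketol; 6 (Z)-1-bromoprop-1-ene
Product: 7 (3Z)-2-[(1R,6S)-2-hydroxy-4,7,7-trimethylbicyclo[4.1.0]hept-3-en-2-yl]pent-3-en-2-ol (Z diol)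
Conditions: 6 (3 equiv), t-BuLi (6 equiv), Et2O, −78 °C; then 5, THF, −78 → −40 °C; H2O
Reagents that add atoms: none
Why: Addition of an alkenyllithium to an α-oxido ketone under chelation control (attack from the side of the vinylic C10–H, away from the cyclopropane C8–H); lithium–bromine exchange and addition keep the Z geometry that later places C15, and the new carbinol center is lost in step 4.

**Step 4**
Reactants: 7 Z diol
Product: 10 1,10-seco-8,11-cycloeremophilane-2,9-dione, via dipotassium dialkoxide 8 (not isolated), via dipotassium bis-enolate 9 (not isolated)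
Conditions: KH (2.5 equiv), 18-crown-6, THF, 0 °C → rt; then AcOH, −78 °C
Reagents that add atoms: none
Why: Dianionic oxy-Cope rearrangement ([3,3]) of a 3,4-dioxido-1,5-diene, in which the C2–C9 bond breaks and C4–C5 forms on the α face through a chair array with the Z-methyl group (C15) axial, so that C15 ends cis to C14 (a boat is disfavoured by the clash of that methyl group with C6); this sets C5 and C4 together, and both C2 epimers of 7 converge on 10 after cold protonation of 9.

**Step 5**
Reactants: 10 1,10-seco-8,11-cycloeremophilane-2,9-dione
Product: 12 10βH-8,11-cycloeremophilane-2,9-dione, via dilithium bis-enolate 11 (not isolated)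
Conditions: LiN(i-Pr)2 (2.3 equiv), THF, −78 → 0 °C (slow addition of 10, high dilution); then Fe(acac)3 (2.2 equiv), −78 °C → rt
Reagents that add atoms: none
Why: Double deprotonation gives bis-enolate 11, in which the C9 ketone can only have enolized toward C10 because C8 is a bridgehead of the C7–C8–C11 cyclopropane, while the methyl ketone enolizes kinetically at C1. One-electron oxidation by Fe(acac)3 (trivalent iron) should turn the more substituted C9–C10 enolate into an α-keto radical at C10, which adds to the terminal carbon C1 of the second enolate, and a second electron transfer converts the resulting ketyl into the C2 ketone. The closest known reaction type is the intramolecular oxidative coupling of two ketone enolates to a cyclic 1,4-diketone. Ring A closes as a six-membered ring in a 6-endo-trig sense with respect to the C1=C2 enolate. The new stereocenter C10 is set by the tether, C1 being delivered to the α face on which the C4 branch already sits (cis fusion), and it is made planar again in step 7 and reset in step 8. The step needs coupling inside the molecule instead of dimerization or aldol closure, which complete double enolization before the oxidant is added and high dilution should secure.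

**Step 6**
Reactants: 12 10βH-8,11-cycloeremophilane-2,9-dione
Product: 13 2,2-ethylenedioxy-10βH-8,11-cycloeremophilan-9-one
Conditions: Me3SiOCH2CH2OSiMe3, Me3SiOTf (cat.), CH2Cl2, −78 → −20 °C
Reagents that add atoms: 1,2-bis(trimethylsilyloxy)ethane, C[Si](C)(C)OCCO[Si](C)(C)C
Why: Acid-catalysed dioxolane formation under aprotic silyl-transfer conditions, selective for the unhindered ring A ketone because the C9 carbonyl is flanked by the ring-fusion carbon and the cyclopropane and is deactivated by conjugation with it; the low temperature should prevent cyclodehydration of the 1,4-diketone to a furan.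

**Step 7**
Reactants: 13 2,2-ethylenedioxy-10βH-8,11-cycloeremophilan-9-one
Product: 15 2,2-ethylenedioxy-9-(triethylsilyloxy)-8,11-cycloeremophil-9-ene, via potassium enolate 14 (not isolated)
Conditions: KN(SiMe3)2, THF, −78 → −20 °C; then Et3SiCl, −78 → 0 °C
Reagents that add atoms: chlorotriethylsilane, CC[Si](Cl)(CC)CC
Why: Enolization and O-silylation, in which C10–H is the only enolizable hydrogen of the C9 ketone (C8 is a cyclopropane bridgehead), so a single tetrasubstituted silyl enol ether should form and any mixture of ring-fusion isomers from step 5 is funnelled into one compound with planar C10.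

**Step 8**
Reactants: 15 2,2-ethylenedioxy-9-(triethylsilyloxy)-8,11-cycloeremophil-9-ene
Product: 16 2,2-ethylenedioxy-9-(triethylsilyloxy)-10βH-eremophila-8,11-diene
Conditions: PhMe (degassed), (Me3Si)2NH (cat.), sealed tube, 210 °C
Reagents that add atoms: none
Why: Thermal homodienyl [1,5]-hydrogen shift (retro-ene reaction) of the 2-siloxy-vinylcyclopropane, in which the endo methyl group on C11 hands a hydrogen suprafacially to the β face of C10 while the C8–C11 bond breaks and the double bond moves to C8=C9; release of cyclopropane strain drives it, it sets 10β-H, gives only the isopropenyl group at C7 with its configuration untouched, and places the enol ether where C8 is to be oxidized.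

**Step 9**
Reactants: 16 2,2-ethylenedioxy-9-(triethylsilyloxy)-10βH-eremophila-8,11-diene
Product: 17 8β-bromo-2,2-ethylenedioxy-10βH-eremophil-11-en-9-one
Conditions: N-bromosuccinimide, NaHCO3, THF, −78 °C
Reagents that add atoms: N-bromosuccinimide, O=C1CCC(=O)N1Br
Why: Electrophilic bromination of the silyl enol ether at C8, where bromine should enter axially on the β face of the half-chair (C4 branch axial on the α side, isopropenyl group equatorial) to give the axial 8β-bromo ketone; the electron-rich enol ether should react far faster than the isopropenyl group.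

**Step 10**
Reactants: 17 8β-bromo ketone; 18 tiglic acid
Product: 19 2,2-ethylenedioxy-8α-[(E)-2-methylbut-2-enoyloxy]-10βH-eremophil-11-en-9-one
Conditions: 18, Cs2CO3, DMF, rt
Reagents that add atoms: none
Why: SN2 displacement of the activated α-keto bromide by cesium tiglate in a dipolar aprotic solvent with inversion at C8, which puts the tiglate in the equatorial 8α position trans to the isopropenyl group; the weakly basic carboxylate should limit elimination and leave C10 untouched.

**Step 11**
Reactants: 19 8α-tigloyloxy 9-ketone
Product: 20 2,2-ethylenedioxy-9α-hydroxy-10βH-eremophil-11-en-8α-yl (E)-2-methylbut-2-enoate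
Conditions: LiBH(s-Bu)3, THF, −78 °C; then AcOH
Reagents that add atoms: none
Why: Ketone reduction by a bulky trialkylborohydride, in which axial attack on the α face is blocked by the syn-axial C4 branch on C5, so hydride should arrive equatorially from the β side and give the axial 9α-alcohol cis to the tiglate; the ketone reacts far faster than the enoate, and acyl migration from equatorial O8 to hindered axial O9 is uphill.

**Step 12**
Reactants: 20 9α-hydroxy 8α-tiglate; 21 senecioic acid
Product: 22 2,2-ethylenedioxy-9α-(3-methylbut-2-enoyloxy)-10βH-eremophil-11-en-8α-yl (E)-2-methylbut-2-enoate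
Conditions: 21, 2,4,6-trichlorobenzoyl chloride, Et3N, THF, rt; then 20, DMAP, PhMe, 60 °C
Reagents that add atoms: none
Why: Yamaguchi esterification of the hindered axial alcohol through the mixed anhydride, chosen because it avoids the acid chloride and amine combination that deconjugates the senecioyl group through a vinylketene; no stereocenter changes.

**Step 13**
Reactants: 22 diester ketal
Product: 23 9α-(3-methylbut-2-enoyloxy)-8α-[(E)-2-methylbut-2-enoyloxy]-10βH-eremophil-11-en-2-one (CNP0181050.1)
Conditions: 1 M HCl (aq), THF, rt
Reagents that add atoms: water, O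
Why: Acid-catalysed hydrolysis of the dioxolane under mild aqueous conditions that should leave both enoate esters and the isopropenyl group untouched and release the C2 ketone of the target.

**Compound list**

1 | (+)-3-carene, (1S,6R)-3,7,7-trimethylbicyclo[4.1.0]hept-3-ene | CC1=CC[C@@H]2[C@H](C1)C2(C)C | starting material
2 | (1R,6S)-4,7,7-trimethylbicyclo[4.1.0]hept-3-en-2-one (car-3-en-5-one) | CC1=CC(=O)[C@@H]2[C@H](C1)C2(C)C | intermediate
3 | ethyl vinyl ether | C=COCC | starting material
4 | (1R,6S)-2-(1-ethoxyethenyl)-4,7,7-trimethylbicyclo[4.1.0]hept-3-en-2-ol, ethoxyvinyl group anti to the CMe2 bridge | CC1=C[C@](O)(C(=C)OCC)[C@@H]2[C@H](C1)C2(C)C | intermediate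
5 | 1-[(1R,6S)-2-hydroxy-4,7,7-trimethylbicyclo[4.1.0]hept-3-en-2-yl]ethan-1-one, acetyl group anti to the CMe2 bridge | CC1=C[C@](O)(C(C)=O)[C@@H]2[C@H](C1)C2(C)C | intermediate
6 | (Z)-1-bromoprop-1-ene | C/C=C\Br | starting material
7 | (3Z)-2-[(1R,6S)-2-hydroxy-4,7,7-trimethylbicyclo[4.1.0]hept-3-en-2-yl]pent-3-en-2-ol, side chain anti to the CMe2 bridge | CC1=C[C@](O)([C@](C)(O)/C=C\C)[C@@H]2[C@H](C1)C2(C)C | intermediate
8 | dipotassium dialkoxide of 7 | CC1=C[C@]([O-])([C@](C)([O-])/C=C\C)[C@@H]2[C@H](C1)C2(C)C.[K+].[K+] | intermediate
9 | dipotassium bis-enolate of 10 (C2=C3, Z, and C9=C10) | C[C@]1(C=C([O-])[C@@H]2[C@H](C1)C2(C)C)[C@@H](C)/C=C(/C)[O-].[K+].[K+] | intermediate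
10 | 1,10-seco-8,11-cycloeremophilane-2,9-dione; (1R,6S)-4,7,7-trimethyl-4-(4-oxopentan-2-yl)bicyclo[4.1.0]heptan-2-one with the side chain α and C14, C15 β | C[C@]1(CC(=O)[C@@H]2[C@H](C1)C2(C)C)[C@@H](C)CC(C)=O | intermediate
11 | dilithium bis-enolate of 10 (C1=C2 and C9=C10) | C[C@]1(C=C([O-])[C@@H]2[C@H](C1)C2(C)C)[C@@H](C)CC(=C)[O-].[Li+].[Li+] | intermediate
12 | 10βH-8,11-cycloeremophilane-2,9-dione (cis-fused, cyclopropane on the β face) | C[C@H]1CC(=O)C[C@@H]2C(=O)[C@@H]3[C@H](C[C@]12C)C3(C)C | intermediate
13 | 2,2-ethylenedioxy-10βH-8,11-cycloeremophilan-9-one | C[C@H]1CC2(OCCO2)C[C@@H]3C(=O)[C@@H]4[C@H](C[C@]13C)C4(C)C | intermediate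
14 | potassium C9–C10 enolate of 13 | C[C@H]1CC2(OCCO2)CC3=C([O-])[C@@H]4[C@H](C[C@]13C)C4(C)C.[K+] | intermediate
15 | 2,2-ethylenedioxy-9-(triethylsilyloxy)-8,11-cycloeremophil-9-ene | C[C@H]1CC2(OCCO2)CC3=C(O[Si](CC)(CC)CC)[C@@H]4[C@H](C[C@]13C)C4(C)C | intermediate
16 | 2,2-ethylenedioxy-9-(triethylsilyloxy)-10βH-eremophila-8,11-diene | C[C@H]1CC2(OCCO2)C[C@@H]3C(O[Si](CC)(CC)CC)=C[C@@H](C(C)=C)C[C@]13C | intermediate
17 | 8β-bromo-2,2-ethylenedioxy-10βH-eremophil-11-en-9-one | C[C@H]1CC2(OCCO2)C[C@@H]3C(=O)[C@@H](Br)[C@@H](C(C)=C)C[C@]13C | intermediate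
18 | tiglic acid, (E)-2-methylbut-2-enoic acid | C/C=C(\C)C(=O)O | starting material
19 | 2,2-ethylenedioxy-8α-[(E)-2-methylbut-2-enoyloxy]-10βH-eremophil-11-en-9-one | C[C@H]1CC2(OCCO2)C[C@@H]3C(=O)[C@H](OC(=O)/C(C)=C/C)[C@@H](C(C)=C)C[C@]13C | intermediate
20 | 2,2-ethylenedioxy-9α-hydroxy-10βH-eremophil-11-en-8α-yl (E)-2-methylbut-2-enoate | C[C@H]1CC2(OCCO2)C[C@@H]3[C@H](O)[C@H](OC(=O)/C(C)=C/C)[C@@H](C(C)=C)C[C@]13C | intermediate
21 | senecioic acid, 3-methylbut-2-enoic acid | CC(C)=CC(=O)O | starting material
22 | 2,2-ethylenedioxy-9α-(3-methylbut-2-enoyloxy)-10βH-eremophil-11-en-8α-yl (E)-2-methylbut-2-enoate | C[C@H]1CC2(OCCO2)C[C@@H]3[C@H](OC(=O)C=C(C)C)[C@H](OC(=O)/C(C)=C/C)[C@@H](C(C)=C)C[C@]13C | intermediate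
23 | CNP0181050.1, 9α-(3-methylbut-2-enoyloxy)-8α-[(E)-2-methylbut-2-enoyloxy]-10βH-eremophil-11-en-2-one | C[C@H]1CC(=O)C[C@@H]2[C@H](OC(=O)C=C(C)C)[C@H](OC(=O)/C(C)=C/C)[C@@H](C(C)=C)C[C@]12C | target

Total steps: 13
Longest linear sequence: 13 steps (1 → 23)

**Steps most likely to fail**

Step 5: a half-formed enolate may close by aldol addition (C10 onto the C2 carbonyl) or couple between molecules before both enolates are in place, and electron transfer may stall at the hindered C10. The fallback sets out from 10: exhaustive silylation (LiN(i-Pr)2, Me3SiCl, THF, −78 °C) gives the isolable bis(trimethylsilyl enol ether) F1, which is oxidized with (NH4)2Ce(NO3)6 and NaHCO3 in MeCN at −10 °C. The radical cation of the more substituted C9–C10 enol ether should add to C1 of the terminal one, and loss of the silyl groups returns the route to 12.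

Step 8: the hydrogen shift may demand a temperature at which the silyl enol ether loses or migrates its silyl group, since the accepting carbon C10 is fully substituted.

Step 4: the rearrangement may pass through a boat-like instead of a chair-like array, which would invert the relation of C15 to C14. The fallback sets out from 5: addition of (E)-prop-1-enyllithium (from (E)-1-bromoprop-1-ene and t-BuLi) gives the E diol F2, which through the boat-like array should be rearranged by the same dialkoxide procedure (KH, 18-crown-6, THF) to diketone 10.

**Further compounds**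

F1 | step 5 | bis(trimethylsilyl enol ether) of 10 (C1=C2 and C9=C10) | C[C@]1(C=C(O[Si](C)(C)C)[C@@H]2[C@H](C1)C2(C)C)[C@@H](C)CC(=C)O[Si](C)(C)C
F2 | step 4 | (3E)-2-[(1R,6S)-2-hydroxy-4,7,7-trimethylbicyclo[4.1.0]hept-3-en-2-yl]pent-3-en-2-ol | CC1=C[C@](O)([C@](C)(O)/C=C/C)[C@@H]2[C@H](C1)C2(C)C
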